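With the six-membered ring numbered C1(=C10H2)–C2–C3(O)–C4(i-Pr)–C5–C9 and the five-membered ring C5–C6(acetyl)–C7(O)–C8–C9, the route cuts the C1–C2 bond. The exocyclic C1=C10 methylene, flanked in the cyclohexane by the C2 methylene and the oxygenated C3, is the imprint of a ketone α-carbon adding across a terminal alkyne. A gold-catalysed 6-exo-dig Conia-ene closure of a C3 enol silyl ether onto a C9 ethynyl group therefore builds the cyclohexanone ring and the methylene in one operation, without a later olefination. The precursor is an all-trans (C9, C5, C6) cyclopentane carrying the ethynyl group, the enol ether arm with C4 already set, a ketal-masked C6 acetyl group and a C7 silyl ether.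

Key step: step 9

Assumption: enone 1 is bought as the enantiopure (R) building block. The bicyclic compounds 18, 19, 25, 26, 28 and 29 are named with the atom labels C1–C10 defined above.

Step 1
Reactants: 1 (4R)-4-{[tert-butyl(dimethyl)silyl]oxy}cyclopent-2-en-1-one; 2 ethynyl(trimethyl)silane
Product: 5 (3S,4R)-4-{[tert-butyl(dimethyl)silyl]oxy}-3-[(trimethylsilyl)ethynyl]cyclopentan-1-one, via lithium (trimethylsilyl)acetylide 3 (not isolated), via dimethyl[(trimethylsilyl)ethynyl]aluminium 4 (not isolated)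
Conditions: 2, n-BuLi, Et2O, −78 → 0 °C; Me2AlCl, 0 °C; then 1, Ni(acac)2/i-Bu2AlH (5 mol%), Et2O, −5 °C
Reagents that add atoms: none
Why: Nickel-catalysed conjugate addition of an alkynylalane to an s-trans cyclic enone is a known reaction of 4-alkoxycyclopentenones, and the alkynyl group should enter the β-carbon anti to the bulky silyloxy group, which sets the future C9 centre.

Step 2
Reactants: 5 (3S,4R)-4-{[tert-butyl(dimethyl)silyl]oxy}-3-[(trimethylsilyl)ethynyl]cyclopentan-1-one
Product: 6 (4R)-4-[(trimethylsilyl)ethynyl]cyclopent-2-en-1-one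
Conditions: DBU, CH2Cl2, −20 → 0 °C
Reagents that add atoms: none
Why: E1cB elimination of the β-silyloxy group transposes the enone without touching the alkynyl-bearing carbon, and a short exposure to the amidine base at low temperature should avoid γ-deprotonation at that centre.

Step 3
Reactants: 7 methyl 3-methylbutanoate
Product: 9 tert-butyl{[(1Z)-1-methoxy-3-methylbut-1-en-1-yl]oxy}dimethylsilane, via lithium ester enolate 8 (not isolated)
Conditions: LiN(i-Pr)2, THF/DMPU, −78 °C; t-BuMe2SiCl, −78 °C → rt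
Reagents that add atoms: tert-butyldimethylsilyl chloride, CC(C)(C)[Si](C)(C)Cl
Why: Kinetic ester enolisation in the presence of the polar cosolvent favours the enolate with O–Li cis to the alkyl group, and O-silylation then gives the (Z)-ketene silyl acetal.

Step 4
Reactants: 6 (4R)-4-[(trimethylsilyl)ethynyl]cyclopent-2-en-1-one; 9 tert-butyl{[(1Z)-1-methoxy-3-methylbut-1-en-1-yl]oxy}dimethylsilane; 10 trimethyl orthoacetate
Product: 12 methyl (2S)-2-[(1S,2R,5R)-2-(1,1-dimethoxyethyl)-3-oxo-5-[(trimethylsilyl)ethynyl]cyclopentyl]-3-methylbutanoate, via enol silyl ether 11 (not isolated)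
Conditions: t-BuMe2SiOTf (10 mol%), CH2Cl2, −78 °C; then 10, Me3SiOTf (20 mol%), −78 → −40 °C; pyridine quench
Reagents that add atoms: none
Why: Tandem Mukaiyama–Michael addition and orthoester alkylation of the resulting enol silyl ether: the ketene acetal should add to the silyl-activated enone at C5 anti to the C9 alkynyl group through an open antiperiplanar transition state (C4–H over the ring, ester carbon anti to C6, isopropyl in the open sector beside C6, the small methoxy rather than the silyloxy group toward C9–H) that fixes C4, and the dimethoxyethyl cation then enters C6 of 11 anti to the new C5 arm.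

Step 5
Reactants: 12 methyl (2S)-2-[(1S,2R,5R)-2-(1,1-dimethoxyethyl)-3-oxo-5-[(trimethylsilyl)ethynyl]cyclopentyl]-3-methylbutanoate
Product: 14 methyl (2S)-2-[(1S,2R,3S,5R)-2-(1,1-dimethoxyethyl)-5-ethynyl-3-hydroxycyclopentyl]-3-methylbutanoate, via silylalkynyl alcohol 13 (not isolated)
Conditions: LiBH(s-Bu)3, THF, −78 °C; then MeOH, K2CO3 (cat.), 0 °C → rt
Reagents that add atoms: none
Why: The bulky borohydride should attack the cyclopentanone from the face opposite the adjacent C6 side chain, giving the C7 alcohol cis to it as with other 2,3-trans-disubstituted cyclopentanones while the hindered ester is inert at −78 °C; methanolic carbonate then protodesilylates the alkyne without enolising C4, which is alpha only to an ester.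

Step 6
Reactants: 14 methyl (2S)-2-[(1S,2R,3S,5R)-2-(1,1-dimethoxyethyl)-5-ethynyl-3-hydroxycyclopentyl]-3-methylbutanoate
Product: 15 (2S)-2-[(1S,2R,3S,5R)-2-(1,1-dimethoxyethyl)-5-ethynyl-3-hydroxycyclopentyl]-N-methoxy-N,3-dimethylbutanamide
Conditions: MeNH(OMe)·HCl, i-PrMgCl (excess), THF, −20 → 0 °C
Reagents that add atoms: N,O-dimethylhydroxylamine hydrochloride, CNOC.Cl
Why: Ester aminolysis by the chloromagnesium amide of N,O-dimethylhydroxylamine (Weinreb amide formation), in which the hydroxyl and alkyne protons only consume extra base and the C7 alkoxide, trans to the arm, cannot lactonise.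

Step 7
Reactants: 15 (2S)-2-[(1S,2R,3S,5R)-2-(1,1-dimethoxyethyl)-5-ethynyl-3-hydroxycyclopentyl]-N-methoxy-N,3-dimethylbutanamide
Product: 16 (3S)-3-[(1R,2R,3S,5R)-2-(1,1-dimethoxyethyl)-5-ethynyl-3-hydroxycyclopentyl]-4-methylpentan-2-one
Conditions: MeMgBr (excess), THF, 0 °C
Reagents that add atoms: methylmagnesium bromide, C[Mg]Br
Why: Weinreb ketone synthesis, in which the magnesium-chelated tetrahedral adduct prevents a second addition and releases the methyl ketone only on work-up, so C4 is not exposed to enolising conditions.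

Step 8
Reactants: 16 (3S)-3-[(1R,2R,3S,5R)-2-(1,1-dimethoxyethyl)-5-ethynyl-3-hydroxycyclopentyl]-4-methylpentan-2-one
Product: 17 tert-butyl({(3S)-3-[(1R,2R,3S,5R)-3-{[tert-butyl(dimethyl)silyl]oxy}-2-(1,1-dimethoxyethyl)-5-ethynylcyclopentyl]-4-methylpent-1-en-2-yl}oxy)dimethylsilane
Conditions: t-BuMe2SiOTf (2.5 equiv), Et3N, CH2Cl2, −78 → −20 °C
Reagents that add atoms: tert-butyldimethylsilyl trifluoromethanesulfonate, CC(C)(C)[Si](C)(C)OS(=O)(=O)C(F)(F)F
Why: Soft enolisation (silyl triflate and amine) removes a proton from the unhindered methyl group rather than from the congested C4 methine and so gives the terminal enol silyl ether with C4 intact, while the C7 hydroxyl is silylated in the same operation and the ketal and terminal alkyne tolerate the cold, amine-buffered medium.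

Step 9
Reactants: 17 tert-butyl({(3S)-3-[(1R,2R,3S,5R)-3-{[tert-butyl(dimethyl)silyl]oxy}-2-(1,1-dimethoxyethyl)-5-ethynylcyclopentyl]-4-methylpent-1-en-2-yl}oxy)dimethylsilane
Product: 18 (4S,5R,6R,7S,9R)-7-{[tert-butyl(dimethyl)silyl]oxy}-6-(1,1-dimethoxyethyl)-4-isopropyl-1-methylidene-trans-hydrindan-3-one
Conditions: (Ph3P)AuCl (10 mol%), AgBF4 (10 mol%), toluene/MeOH (10:1), rt → 40 °C
Reagents that add atoms: none
Why: The cationic monovalent gold complex generated from (Ph3P)AuCl and AgBF4 coordinates the terminal C1≡C10 alkyne, and the nucleophilic C2 of the enol silyl ether attacks C1 anti to gold to give a vinylgold species and a silyloxocarbenium ion; methanol then takes the silyl group and protonates the C–Au bond, releasing the catalyst and the β,γ-unsaturated ketone. The closest known reaction type is the gold-catalysed Conia-ene-type carbocyclisation of silyl enol ethers onto alkynes, which includes six-membered ring closures. The cyclohexanone ring closes 6-exo-dig, leaving C10 outside the ring. No stereocentre is formed: the trans ring fusion follows from the trans C5/C9 substitution of the cyclopentane, and C4 is untouched because the enol ether is regiodefined toward C2. The step needs exo rather than 7-endo closure, C- rather than O-attack, and survival of the ketal and of the deconjugated alkene; these should be secured by the terminal alkyne (attack at the substituted carbon C1), by the much higher nucleophilicity of the enol ether compared with the ketal and silyl ether oxygens, by methanol as proton source (any ketal exchange regenerates the same dimethyl ketal) and by the base-free medium.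

Step 10
Reactants: 18 (4S,5R,6R,7S,9R)-7-{[tert-butyl(dimethyl)silyl]oxy}-6-(1,1-dimethoxyethyl)-4-isopropyl-1-methylidene-trans-hydrindan-3-one
Product: 19 (3R,4S,5R,6R,7S,9R)-7-{[tert-butyl(dimethyl)silyl]oxy}-6-(1,1-dimethoxyethyl)-4-isopropyl-1-methylidene-trans-hydrindan-3-ol
Conditions: LiBH(s-Bu)3, THF, −78 °C
Reagents that add atoms: none
Why: Hydride addition from the bulky borohydride along the equatorial trajectory, away from the axial C5–H, should give the axial C3 alcohol cis to the equatorial isopropyl group (the menthone-to-neomenthol sense), and it is fast enough at −78 °C that the alkene stays out of conjugation.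

Step 11
Reactants: 20 angelic acid, (2Z)-2-methylbut-2-enoic acid
Product: 21 (2Z)-2-methylbut-2-en-1-ol
Conditions: LiAlH4, Et2O, 0 °C
Reagents that add atoms: none
Why: Aluminium hydride reduction of the carboxylic acid to the primary allylic alcohol, which leaves the trisubstituted (Z)-alkene in place.

Step 12
Reactants: 21 (2Z)-2-methylbut-2-en-1-ol
Product: 22 [(2R,3S)-2,3-dimethyloxiran-2-yl]methanol
Conditions: Ti(Oi-Pr)4 (10 mol%), D-(−)-diisopropyl tartrate (12 mol%), t-BuOOH, 4 Å molecular sieves, CH2Cl2, −20 °C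
Reagents that add atoms: tert-butyl hydroperoxide, CC(C)(C)OO
Why: Sharpless asymmetric epoxidation, in which the D-(−)-tartrate catalyst should deliver oxygen to the alkene face that gives the (2R,3S)-epoxy alcohol according to the empirical face-selection rule of this reaction, the two methyl groups staying trans as in the (Z)-alkene.

Step 13
Reactants: 22 [(2R,3S)-2,3-dimethyloxiran-2-yl]methanol
Product: 23 (2S,3S)-2,3-dimethyloxirane-2-carboxylic acid
Conditions: RuCl3 (cat.), NaIO4, CCl4/MeCN/H2O, rt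
Reagents that add atoms: water, O
Why: Oxidation of the primary alcohol to the acid by RuO4 generated in situ, a standard route from epoxy alcohols to glycidic acids that leaves the epoxide untouched (the C2 descriptor changes from R to S only because the priorities change).

Step 14
Reactants: 19 (3R,4S,5R,6R,7S,9R)-7-{[tert-butyl(dimethyl)silyl]oxy}-6-(1,1-dimethoxyethyl)-4-isopropyl-1-methylidene-trans-hydrindan-3-ol; 23 (2S,3S)-2,3-dimethyloxirane-2-carboxylic acid
Product: 25 (3R,4S,5R,6R,7S,9R)-7-{[tert-butyl(dimethyl)silyl]oxy}-6-(1,1-dimethoxyethyl)-4-isopropyl-1-methylidene-trans-hydrindan-3-yl (2S,3S)-2,3-dimethyloxirane-2-carboxylate, via mixed anhydride 24 (not isolated)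
Conditions: 23, 2,4,6-Cl3C6H2COCl, Et3N, THF, rt; then 19, DMAP (cat.), toluene, rt → 50 °C
Reagents that add atoms: none
Why: Yamaguchi esterification, in which the alcohol attacks the unshielded aliphatic carbonyl of mixed anhydride 24 under DMAP catalysis with retention at C3 and at both epoxide carbons.

Step 15
Reactants: 25 (3R,4S,5R,6R,7S,9R)-7-{[tert-butyl(dimethyl)silyl]oxy}-6-(1,1-dimethoxyethyl)-4-isopropyl-1-methylidene-trans-hydrindan-3-yl (2S,3S)-2,3-dimethyloxirane-2-carboxylate
Product: 26 (3R,4S,5R,6R,7S,9R)-6-(1,1-dimethoxyethyl)-7-hydroxy-4-isopropyl-1-methylidene-trans-hydrindan-3-yl (2S,3S)-2,3-dimethyloxirane-2-carboxylate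
Conditions: Bu4NF, AcOH, THF, rt → 40 °C
Reagents that add atoms: none
Why: Fluoride-induced cleavage of the silyl ether, with acetic acid buffering so that the epoxy ester is not saponified and with the ketal inert to fluoride.

Step 16
Reactants: 26 (3R,4S,5R,6R,7S,9R)-6-(1,1-dimethoxyethyl)-7-hydroxy-4-isopropyl-1-methylidene-trans-hydrindan-3-yl (2S,3S)-2,3-dimethyloxirane-2-carboxylate; 20 angelic acid
Product: 28 (3R,4S,5R,6R,7S,9R)-6-(1,1-dimethoxyethyl)-4-isopropyl-1-methylidene-7-{[(2Z)-2-methylbut-2-enoyl]oxy}-trans-hydrindan-3-yl (2S,3S)-2,3-dimethyloxirane-2-carboxylate, via mixed anhydride 27 (not isolated)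
Conditions: 20, 2,4,6-Cl3C6H2COCl, Et3N, toluene, rt; then 26, 75 °C
Reagents that add atoms: none
Why: Acylation through the mixed trichlorobenzoic anhydride without a nucleophilic catalyst, a protocol used for angelates because it avoids the addition–elimination pathway that isomerises them to tiglates, with retention at C7.

Step 17
Reactants: 28 (3R,4S,5R,6R,7S,9R)-6-(1,1-dimethoxyethyl)-4-isopropyl-1-methylidene-7-{[(2Z)-2-methylbut-2-enoyl]oxy}-trans-hydrindan-3-yl (2S,3S)-2,3-dimethyloxirane-2-carboxylate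
Product: 29 (3R,4S,5R,6R,7S,9R)-6-acetyl-4-isopropyl-1-methylidene-7-{[(2Z)-2-methylbut-2-enoyl]oxy}-trans-hydrindan-3-yl (2S,3S)-2,3-dimethyloxirane-2-carboxylate (CNP0300602.1)
Conditions: PPTS, acetone/H2O, rt
Reagents that add atoms: water, O
Why: Mild acid-catalysed ketal hydrolysis frees the C6 acetyl group under conditions that the glycidic ester, the angelate and the 1,1-disubstituted alkene should tolerate and that do not enolise C6.

Compound list

1 | (4R)-4-{[tert-butyl(dimethyl)silyl]oxy}cyclopent-2-en-1-one | O=C1C=C[C@H](O[Si](C)(C)C(C)(C)C)C1 | starting material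
2 | ethynyl(trimethyl)silane | C#C[Si](C)(C)C | starting material
3 | lithium (trimethylsilyl)acetylide | [Li]C#C[Si](C)(C)C | intermediate
4 | dimethyl[(trimethylsilyl)ethynyl]aluminium | C[Al](C)C#C[Si](C)(C)C | intermediate
5 | (3S,4R)-4-{[tert-butyl(dimethyl)silyl]oxy}-3-[(trimethylsilyl)ethynyl]cyclopentan-1-one | O=C1C[C@@H](C#C[Si](C)(C)C)[C@H](O[Si](C)(C)C(C)(C)C)C1 | intermediate
6 | (4R)-4-[(trimethylsilyl)ethynyl]cyclopent-2-en-1-one | O=C1C=C[C@H](C#C[Si](C)(C)C)C1 | intermediate
7 | methyl 3-methylbutanoate | COC(=O)CC(C)C | starting material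
8 | lithium (Z)-enolate of methyl 3-methylbutanoate | CC(C)/C=C(/OC)O[Li] | intermediate
9 | tert-butyl{[(1Z)-1-methoxy-3-methylbut-1-en-1-yl]oxy}dimethylsilane | CC(C)/C=C(/OC)O[Si](C)(C)C(C)(C)C | intermediate
10 | trimethyl orthoacetate (1,1,1-trimethoxyethane) | CC(OC)(OC)OC | starting material
11 | methyl (2S)-2-[(1S,5R)-3-{[tert-butyl(dimethyl)silyl]oxy}-5-[(trimethylsilyl)ethynyl]cyclopent-2-en-1-yl]-3-methylbutanoate | COC(=O)[C@@H](C(C)C)[C@@H]1C=C(O[Si](C)(C)C(C)(C)C)C[C@H]1C#C[Si](C)(C)C | intermediate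
12 | methyl (2S)-2-[(1S,2R,5R)-2-(1,1-dimethoxyethyl)-3-oxo-5-[(trimethylsilyl)ethynyl]cyclopentyl]-3-methylbutanoate | COC(=O)[C@@H](C(C)C)[C@@H]1[C@@H](C(C)(OC)OC)C(=O)C[C@H]1C#C[Si](C)(C)C | intermediate
13 | methyl (2S)-2-[(1S,2R,3S,5R)-2-(1,1-dimethoxyethyl)-3-hydroxy-5-[(trimethylsilyl)ethynyl]cyclopentyl]-3-methylbutanoate | COC(=O)[C@@H](C(C)C)[C@@H]1[C@@H](C(C)(OC)OC)[C@@H](O)C[C@H]1C#C[Si](C)(C)C | intermediate
14 | methyl (2S)-2-[(1S,2R,3S,5R)-2-(1,1-dimethoxyethyl)-5-ethynyl-3-hydroxycyclopentyl]-3-methylbutanoate | COC(=O)[C@@H](C(C)C)[C@@H]1[C@@H](C(C)(OC)OC)[C@@H](O)C[C@H]1C#C | intermediate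
15 | (2S)-2-[(1S,2R,3S,5R)-2-(1,1-dimethoxyethyl)-5-ethynyl-3-hydroxycyclopentyl]-N-methoxy-N,3-dimethylbutanamide | CON(C)C(=O)[C@@H](C(C)C)[C@@H]1[C@@H](C(C)(OC)OC)[C@@H](O)C[C@H]1C#C | intermediate
16 | (3S)-3-[(1R,2R,3S,5R)-2-(1,1-dimethoxyethyl)-5-ethynyl-3-hydroxycyclopentyl]-4-methylpentan-2-one | CC(=O)[C@@H](C(C)C)[C@@H]1[C@@H](C(C)(OC)OC)[C@@H](O)C[C@H]1C#C | intermediate
17 | tert-butyl({(3S)-3-[(1R,2R,3S,5R)-3-{[tert-butyl(dimethyl)silyl]oxy}-2-(1,1-dimethoxyethyl)-5-ethynylcyclopentyl]-4-methylpent-1-en-2-yl}oxy)dimethylsilane | C=C(O[Si](C)(C)C(C)(C)C)[C@@H](C(C)C)[C@@H]1[C@@H](C(C)(OC)OC)[C@@H](O[Si](C)(C)C(C)(C)C)C[C@H]1C#C | intermediate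
18 | (4S,5R,6R,7S,9R)-7-{[tert-butyl(dimethyl)silyl]oxy}-6-(1,1-dimethoxyethyl)-4-isopropyl-1-methylidene-trans-hydrindan-3-one | C=C1CC(=O)[C@@H](C(C)C)[C@@H]2[C@@H](C(C)(OC)OC)[C@@H](O[Si](C)(C)C(C)(C)C)C[C@@H]12 | intermediate
19 | (3R,4S,5R,6R,7S,9R)-7-{[tert-butyl(dimethyl)silyl]oxy}-6-(1,1-dimethoxyethyl)-4-isopropyl-1-methylidene-trans-hydrindan-3-ol | C=C1C[C@@H](O)[C@@H](C(C)C)[C@@H]2[C@@H](C(C)(OC)OC)[C@@H](O[Si](C)(C)C(C)(C)C)C[C@@H]12 | intermediate
20 | angelic acid, (2Z)-2-methylbut-2-enoic acid | C/C=C(/C)C(=O)O | starting material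
21 | (2Z)-2-methylbut-2-en-1-ol | OC/C(C)=C\C | intermediate
22 | [(2R,3S)-2,3-dimethyloxiran-2-yl]methanol | OC[C@@]1(C)O[C@H]1C | intermediate
23 | (2S,3S)-2,3-dimethyloxirane-2-carboxylic acid | OC(=O)[C@@]1(C)O[C@H]1C | intermediate
24 | (2S,3S)-2,3-dimethyloxirane-2-carboxylic 2,4,6-trichlorobenzoic anhydride | O=C(OC(=O)c1c(Cl)cc(Cl)cc1Cl)[C@@]2(C)O[C@H]2C | intermediate
25 | (3R,4S,5R,6R,7S,9R)-7-{[tert-butyl(dimethyl)silyl]oxy}-6-(1,1-dimethoxyethyl)-4-isopropyl-1-methylidene-trans-hydrindan-3-yl (2S,3S)-2,3-dimethyloxirane-2-carboxylate | C=C1C[C@@H](OC(=O)[C@@]3(C)O[C@H]3C)[C@@H](C(C)C)[C@@H]2[C@@H](C(C)(OC)OC)[C@@H](O[Si](C)(C)C(C)(C)C)C[C@@H]12 | intermediate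
26 | (3R,4S,5R,6R,7S,9R)-6-(1,1-dimethoxyethyl)-7-hydroxy-4-isopropyl-1-methylidene-trans-hydrindan-3-yl (2S,3S)-2,3-dimethyloxirane-2-carboxylate | C=C1C[C@@H](OC(=O)[C@@]3(C)O[C@H]3C)[C@@H](C(C)C)[C@@H]2[C@@H](C(C)(OC)OC)[C@@H](O)C[C@@H]12 | intermediate
27 | (2Z)-2-methylbut-2-enoic 2,4,6-trichlorobenzoic anhydride | C/C=C(/C)C(=O)OC(=O)c1c(Cl)cc(Cl)cc1Cl | intermediate
28 | (3R,4S,5R,6R,7S,9R)-6-(1,1-dimethoxyethyl)-4-isopropyl-1-methylidene-7-{[(2Z)-2-methylbut-2-enoyl]oxy}-trans-hydrindan-3-yl (2S,3S)-2,3-dimethyloxirane-2-carboxylate | C=C1C[C@@H](OC(=O)[C@@]3(C)O[C@H]3C)[C@@H](C(C)C)[C@@H]2[C@@H](C(C)(OC)OC)[C@@H](OC(=O)/C(C)=C\C)C[C@@H]12 | intermediate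
29 | (3R,4S,5R,6R,7S,9R)-6-acetyl-4-isopropyl-1-methylidene-7-{[(2Z)-2-methylbut-2-enoyl]oxy}-trans-hydrindan-3-yl (2S,3S)-2,3-dimethyloxirane-2-carboxylate (CNP0300602.1) | C=C1C[C@@H](OC(=O)[C@@]2(C)O[C@H]2C)[C@@H](C(C)C)[C@@H]2[C@@H](C(C)=O)[C@@H](OC(=O)/C(C)=C\C)C[C@@H]12 | target

Total step count: 17 (13 in the main line, 1 for the ketene acetal, 3 for the epoxy acid).
Longest linear sequence: 13 steps (1 to 29 through steps 1, 2, 4–10 and 14–17).

Steps most likely to fail

Step 9. Protodesilylation of the enol ether may outrun ring closure, because the trans-fused ring has to form beside the bulky C6 ketal. A ketal oxygen, which sits cis-1,3 to the alkyne, may also intercept the gold-activated alkyne. The fallback sets out from 17 and comes back at 18, and it makes the C1–C2 bond by a radical instead of a polar closure. N-Iodosuccinimide in THF at −78 °C would convert the enol silyl ether into the iodomethyl ketone (3S)-3-[(1R,2R,3S,5R)-3-{[tert-butyl(dimethyl)silyl]oxy}-2-(1,1-dimethoxyethyl)-5-ethynylcyclopentyl]-1-iodo-4-methylpentan-2-one F1. Slow addition of Bu3SnH with AIBN in benzene at 80 °C would then generate the α-keto radical, which should close 6-exo-dig onto the alkyne. The resulting vinyl radical takes hydrogen from the stannane and gives 18 under neutral conditions that cannot move the alkene into conjugation.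

Step 4. Poor discrimination between the two faces of the nucleophilic ketene acetal carbon (open transition states of similar energy) would erode the configuration at C4. The coupling would then give the C4-epimeric keto ester methyl (2R)-2-[(1S,2R,5R)-2-(1,1-dimethoxyethyl)-3-oxo-5-[(trimethylsilyl)ethynyl]cyclopentyl]-3-methylbutanoate F2 beside 12. The fallback sets out from 6 and 9, accepts the mixture, corrects C4 afterwards by enolate protonation, and comes back at 14.
- The mixture would be taken through step 5, which turns F2 into the silylalkynyl alcohol methyl (2R)-2-[(1S,2R,3S,5R)-2-(1,1-dimethoxyethyl)-3-hydroxy-5-[(trimethylsilyl)ethynyl]cyclopentyl]-3-methylbutanoate F3 and then into the C4-epimeric hydroxy ester methyl (2R)-2-[(1S,2R,3S,5R)-2-(1,1-dimethoxyethyl)-5-ethynyl-3-hydroxycyclopentyl]-3-methylbutanoate F4.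
- F4, alone or mixed with 14, would be deprotonated with excess LiN(i-Pr)2 in THF (−78 → −20 °C) to the trilithium ester enolate F5 and reprotonated at −78 °C with acetic acid.
- With C5–H lying in the enolate plane to relieve allylic strain, the proton should arrive from the side of the slim ethynyl-bearing C9 and not from the ketal-bearing C6. That is the C4 configuration of 14. Material left as F4 is recycled.

Step 1. Catalyst deactivation or competing 1,2-addition may stall the alkynyl transfer, and early loss of silanolate from the aluminium enolate may open the way to a second addition. The fallback sets out from 2 through alane 4 and comes back at 6, using hydroxyl-directed delivery without nickel. The free hydroxy enone (4S)-4-hydroxycyclopent-2-en-1-one F6 would be treated with excess 4 in Et2O/toluene. The aluminium alkoxide formed first should hand the alkynyl group to the β-carbon on its own face, giving the cis-hydroxy ketone (3S,4S)-4-hydroxy-3-[(trimethylsilyl)ethynyl]cyclopentan-1-one F7. MsCl and Et3N at 0 °C would then give the mesylate (1S,2S)-4-oxo-2-[(trimethylsilyl)ethynyl]cyclopentyl methanesulfonate F8, which eliminates in the same flask to 6 under a weaker base than the one used in step 2.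

Further compounds

F1 | step 9 | (3S)-3-[(1R,2R,3S,5R)-3-{[tert-butyl(dimethyl)silyl]oxy}-2-(1,1-dimethoxyethyl)-5-ethynylcyclopentyl]-1-iodo-4-methylpentan-2-one | ICC(=O)[C@@H](C(C)C)[C@@H]1[C@@H](C(C)(OC)OC)[C@@H](O[Si](C)(C)C(C)(C)C)C[C@H]1C#C
F2 | step 4 | methyl (2R)-2-[(1S,2R,5R)-2-(1,1-dimethoxyethyl)-3-oxo-5-[(trimethylsilyl)ethynyl]cyclopentyl]-3-methylbutanoate | COC(=O)[C@H](C(C)C)[C@@H]1[C@@H](C(C)(OC)OC)C(=O)C[C@H]1C#C[Si](C)(C)C
F3 | step 4 | methyl (2R)-2-[(1S,2R,3S,5R)-2-(1,1-dimethoxyethyl)-3-hydroxy-5-[(trimethylsilyl)ethynyl]cyclopentyl]-3-methylbutanoate | COC(=O)[C@H](C(C)C)[C@@H]1[C@@H](C(C)(OC)OC)[C@@H](O)C[C@H]1C#C[Si](C)(C)C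
F4 | step 4 | methyl (2R)-2-[(1S,2R,3S,5R)-2-(1,1-dimethoxyethyl)-5-ethynyl-3-hydroxycyclopentyl]-3-methylbutanoate | COC(=O)[C@H](C(C)C)[C@@H]1[C@@H](C(C)(OC)OC)[C@@H](O)C[C@H]1C#C
F5 | step 4 | trilithium ester enolate of F4 (lithium enolate, lithium alkoxide, lithium acetylide) | [Li]OC(OC)=C(C(C)C)[C@@H]1[C@@H](C(C)(OC)OC)[C@@H](O[Li])C[C@H]1C#C[Li]
F6 | step 1 | (4S)-4-hydroxycyclopent-2-en-1-one | O=C1C=C[C@@H](O)C1
F7 | step 1 | (3S,4S)-4-hydroxy-3-[(trimethylsilyl)ethynyl]cyclopentan-1-one | O=C1C[C@@H](C#C[Si](C)(C)C)[C@@H](O)C1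
F8 | step 1 | (1S,2S)-4-oxo-2-[(trimethylsilyl)ethynyl]cyclopentyl methanesulfonate | O=C1C[C@@H](C#C[Si](C)(C)C)[C@@H](OS(C)(=O)=O)C1
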